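**Plan**

1. Retrosynthesis (labdane numbering): the C7 carbinol is taken back to a C7 ketone and the three esters to a 2,3,20-triol. The C9–C11 bond and the C7 oxygen are taken back to an alkylative 1,3-carbonyl transposition of an 8-methyl-Δ7-9-ketone with a C11–C16 organometallic made from (R)-linalool.
2. Ring B is then cut at C8. Its C9(=O)–C8(X)=C7 unit, next to quaternary C10, is what a dihalocarbene leaves when it inserts one carbon between the two carbons of a cyclopentanone silyl enol ether. Ring B therefore comes from the five-membered ring C5–C6–C7–C9–C10 of a trans-hydrindan-9-one; C17 is joined to C8 by Suzuki coupling of the bromide.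
3. Ring A is cut at C2=C3 (ring-closing metathesis), at C1–C10 (enolate allylation) and at C4–C5 (conjugate reverse prenylation of a cyclopentenone ester whose CO2Me is C20).
4. Forward order: cyclopentanone core, ring A (metathesis, then dihydroxylation), five-to-six expansion to ring B, side chain, carbonyl transposition, acylations, reduction.
5. Stereochemistry: C5 from a Cu(OTf)2/bis(oxazoline)-catalysed Hosomi–Sakurai addition; C10 by allylation anti to the C5 substituent (trans ring fusion); C2 and C3 by α-face OsO4 dihydroxylation; C13 from (R)-linalool; C7 by Corey–Bakshi–Shibata reduction; the Z ester from angelic acid.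

Key step: step 10

Remark: atoms are numbered as in the labdane skeleton of the target (C20 = CH2O on C10, C17 = CH3 on C8, C18/C19 = CH3 on C4); α is the face of H-5, β the face of C20; in the hydrindane intermediates C8 is absent and C9 is bonded to C7.

Assumption: the (R,R) ligand in step 2 is taken to expose the enone face that leads to (5R)-6; if the sense of induction is the reverse, the (S,S) ligand is used.

**Route**

Step 1
Reactants: 1 methyl 2-oxocyclopentane-1-carboxylate
Product: 4 methyl 5-oxocyclopent-1-ene-1-carboxylate, via α-phenylselanyl keto ester 2 (not isolated), via selenoxide 3 (not isolated)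
Conditions: PhSeCl, pyridine, CH2Cl2, 0 °C; then 30% H2O2, 0 °C to rt; used at once
Reagents that add atoms: none
Why: α-Selenenylation of the β-keto ester, oxidation to the selenoxide and its syn elimination (selenoxide elimination) should give the doubly activated enone, which forms no stereocentre and is used directly because it dimerises on standing.

Step 2
Reactants: 4 methyl 5-oxocyclopent-1-ene-1-carboxylate; 5 trimethyl(3-methylbut-2-en-1-yl)silane
Product: 6 methyl (5R)-5-(2-methylbut-3-en-2-yl)-2-oxocyclopentane-1-carboxylate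
Conditions: Cu(OTf)2 (10 mol %), (R,R)-t-Bu-box [2,2′-(propane-2,2-diyl)bis((4R)-4-tert-butyl-4,5-dihydrooxazole)] (11 mol %), 4 Å molecular sieves, CH2Cl2, −78 to −20 °C; aq. NH4Cl
Reagents that add atoms: none
Why: Catalytic enantioselective Hosomi–Sakurai conjugate allylation: the keto ester chelates the Cu(OTf)2–bis(oxazoline) complex and the allylsilane attacks C5 through its γ-carbon (SE2′), which should install C4 with both methyl groups and the C3=C2 vinyl group and set C5 by catalyst control of the enone face.

Step 3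
Reactants: 6 methyl (5R)-5-(2-methylbut-3-en-2-yl)-2-oxocyclopentane-1-carboxylate
Product: 7 methyl (1R,5S)-5-(2-methylbut-3-en-2-yl)-2-oxo-1-(prop-2-en-1-yl)cyclopentane-1-carboxylate
Conditions: allyl bromide, K2CO3, acetone, 56 °C
Reagents that add atoms: allyl bromide, C=CCBr
Why: C-Allylation of the β-keto ester enolate should occur on the face anti to the bulky tert-alkyl group on C5, setting quaternary C10 with allyl (C1, C2) trans to the C5 substituent and CO2Me (C20) cis to it, the relationship that becomes the trans ring fusion.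

Step 4
Reactants: 7 methyl (1R,5S)-5-(2-methylbut-3-en-2-yl)-2-oxo-1-(prop-2-en-1-yl)cyclopentane-1-carboxylate
Product: 8 methyl (3aS,7aR)-4,4-dimethyl-1-oxo-2,3,3a,4,7,7a-hexahydro-1H-indene-7a-carboxylate
Conditions: second-generation Grubbs catalyst (H2IMes)(PCy3)Cl2Ru=CHPh (5 mol %), CH2Cl2, 40 °C
Reagents that add atoms: none
Why: Ring-closing olefin metathesis of the two terminal alkenes on the trans-disposed arms should close six-membered ring A at C2=C3 with loss of ethylene and without touching a stereocentre.

Step 5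
Reactants: 8 methyl (3aS,7aR)-4,4-dimethyl-1-oxo-2,3,3a,4,7,7a-hexahydro-1H-indene-7a-carboxylate
Product: 9 2α,3α-diol of 8 (both OH cis to H-5 and trans to CO2Me)
Conditions: OsO4 (2 mol %), N-methylmorpholine N-oxide, acetone/H2O (8:1), rt
Reagents that add atoms: osmium tetroxide, O=[Os](=O)(=O)=O; N-methylmorpholine N-oxide, C[N+]1([O-])CCOCC1; water, O
Why: Upjohn dihydroxylation should add both oxygens syn from the α face, because the β face of the only alkene is screened by the axial CO2Me on C10 and the axial 4β-methyl group; this sets C2 and C3.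

Step 6
Reactants: 9 2α,3α-diol of 8
Product: 10 2α,3α-O-isopropylidene keto ester
Conditions: 2,2-dimethoxypropane, pyridinium p-toluenesulfonate (cat.), acetone, rt
Reagents that add atoms: 2,2-dimethoxypropane, COC(C)(C)OC
Why: Acid-catalysed transketalisation should protect the cis-diol as its acetonide for the basic, organometallic and oxidative steps that follow.

Step 7
Reactants: 10 2α,3α-O-isopropylidene keto ester
Product: 11 C9 triisopropylsilyl enol ether (C9=C7) of 10
Conditions: TIPSOTf, Et3N, CH2Cl2, 0 °C to rt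
Reagents that add atoms: triisopropylsilyl trifluoromethanesulfonate, CC(C)[Si](OS(=O)(=O)C(F)(F)F)(C(C)C)C(C)C
Why: Soft enolisation of the ketone, which can enolise only towards C7 because C10 is quaternary, should give the silyl enol ether that masks the ketone during ester reduction and serves as the activating group for the ring expansion.

Step 8
Reactants: 11 C9 triisopropylsilyl enol ether of 10
Product: 12 C20 primary alcohol (enol ether retained)
Conditions: LiAlH4, Et2O, 0 °C; aq. potassium sodium tartrate work-up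
Reagents that add atoms: none
Why: Hydride reduction of the neopentyl ester should give the C20 alcohol while the silyl enol ether is inert to LiAlH4; with the ketone masked, neither ketone reduction nor retro-aldol loss of C20 can occur.

Step 9
Reactants: 12 C20 primary alcohol
Product: 13 C20 triisopropylsilyl ether of 12 (bis-silyl compound)
Conditions: TIPSOTf, 2,6-lutidine, CH2Cl2, −78 to 0 °C
Reagents that add atoms: triisopropylsilyl trifluoromethanesulfonate, CC(C)[Si](OS(=O)(=O)C(F)(F)F)(C(C)C)C(C)C
Why: Silylation of the primary alcohol should give a base-stable and mild-acid-stable C20 ether that lasts until step 19.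

Step 10
Reactants: 13 C20 triisopropylsilyl ether of 12 (bis-silyl compound)
Product: 15 8-bromo-Δ7-en-9-one of the trans-decalin (2α,3α-acetonide; 10β-CH2OTIPS; 5α-H), via dibromocyclopropane 14 (not isolated)
Conditions: CHBr3 (2 equiv), KOtBu (1.8 equiv), pentane, −30 °C; aq. NH4Cl at −30 °C; then toluene, 60 °C
Reagents that add atoms: bromoform, BrC(Br)Br
Why: KOtBu and CHBr3 give dibromocarbene, which adds in a concerted cheletropic [2+1] manner to the electron-rich C9=C7 enol ether from the α face (anti to the β-CH2OTIPS group on C10) and so closes the cyclopropane C9–C8–C7 of the 1-siloxy-6,6-dibromobicyclo[3.1.0]hexane 14. The bromine that lies endo to the five-membered ring then leaves while the fused C9–C7 bond opens in the thermally allowed disrotatory two-electron electrocyclic mode, the oxygen on C9 stabilising the 1-siloxyallyl cation, and transfer of the silyl group to bromide leaves the 8-bromo-Δ7-9-ketone; the five-membered ring has thereby become six-membered ring B with C8 inserted between C9 and C7. The closest known reaction type is the dihalocarbene ring expansion of cyclic silyl enol ethers to 2-halocycloalk-2-enones, the carbocyclic counterpart of the Ciamician–Dennstedt reaction. No lasting stereocentre is created: the two cyclopropane stereocentres vanish on opening, and C5 and C10 are not involved. The step needs chemoselective cyclopropanation, secured because the enol ether is the only C=C bond in 13; it needs an endo leaving group, guaranteed because CBr2 always places one bromine endo; and it needs one enone regiochemistry, fixed by the siloxy group (C9 becomes C=O and the carbene carbon becomes C8).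

Step 11
Reactants: 15 8-bromo-Δ7-en-9-one
Product: 16 8-methyl-Δ7-en-9-one (2α,3α-acetonide; 10β-CH2OTIPS)
Conditions: MeB(OH)2, Pd(OAc)2 (5 mol %), SPhos (10 mol %), K3PO4, toluene/H2O (10:1), 80 °C
Reagents that add atoms: methylboronic acid, CB(O)O
Why: Suzuki–Miyaura coupling of the α-bromo enone (oxidative addition of the vinyl C–Br bond to zerovalent palladium, transmetalation from the methylboronate, reductive elimination) should put C17 on C8 without touching the enone.

Step 12
Reactants: 17 (R)-(−)-linalool
Product: 18 (R)-linalool triethylsilyl ether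
Conditions: TESOTf, 2,6-lutidine, CH2Cl2, −78 to 0 °C
Reagents that add atoms: triethylsilyl trifluoromethanesulfonate, CC[Si](CC)(CC)OS(=O)(=O)C(F)(F)F
Why: Silyl triflate with a hindered base should protect the tertiary allylic alcohol (C13–OH), which would not survive the chromium oxidation of step 16.

Step 13
Reactants: 18 (R)-linalool triethylsilyl ether
Product: 20 (4R)-4-methyl-4-(triethylsilyloxy)hex-5-enoic acid, via aldehyde 19 (not isolated)
Conditions: O3 (1 equiv, Sudan red end point), CH2Cl2, −78 °C; PPh3; then NaClO2, NaH2PO4, 2-methylbut-2-ene, t-BuOH/H2O, rt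
Reagents that add atoms: ozone, [O-][O+]=O; sodium chlorite, [Na+].[O-]Cl=O
Why: Ozone should cleave the electron-rich trisubstituted alkene much faster than the vinyl group next to the quaternary silyloxy carbon, and Pinnick oxidation of the aldehyde then gives the acid with C13 untouched.

Step 14
Reactants: 20 (4R)-4-methyl-4-(triethylsilyloxy)hex-5-enoic acid
Product: 22 (3R)-5-iodo-3-methyl-3-(triethylsilyloxy)pent-1-ene, via Barton ester 21 (not isolated)
Conditions: 1-hydroxypyridine-2(1H)-thione, DCC, DMAP (cat.), CH2Cl2, 0 °C, dark; then CHI3, benzene, tungsten lamp, 60 °C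
Reagents that add atoms: iodoform, IC(I)I
Why: Barton decarboxylation: the thiohydroxamate ester fragments to the primary C11 radical, which should abstract iodine from iodoform faster than it can add to the remote vinyl group, shortening the chain by one carbon.

Step 15
Reactants: 22 (3R)-5-iodo-3-methyl-3-(triethylsilyloxy)pent-1-ene; 16 8-methyl-Δ7-en-9-one
Product: 24 (13R)-2α,3α-isopropylidenedioxy-13-(triethylsilyloxy)-20-(triisopropylsilyloxy)labda-7,14-dien-9-ol, via organolithium 23 (not isolated)
Conditions: t-BuLi (2.1 equiv), Et2O/pentane, −78 °C; anhydrous CeCl3, THF, −78 °C; then 16, −78 to −40 °C; aq. NH4Cl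
Reagents that add atoms: none
Why: Iodine–lithium exchange gives the primary alkyllithium (kept cold in ether to suppress silyl migration) and transmetalation to the less basic organocerium should favour 1,2-addition over enolisation at the hindered C9 ketone, forming the C9–C11 bond; attack anti to the C10 substituent is expected (9β-OH), but this centre is removed in step 16.

Step 16
Reactants: 24 (13R)-2α,3α-isopropylidenedioxy-13-(triethylsilyloxy)-20-(triisopropylsilyloxy)labda-7,14-dien-9-ol
Product: 25 (13R)-2α,3α-isopropylidenedioxy-13-(triethylsilyloxy)-20-(triisopropylsilyloxy)labda-8,14-dien-7-one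
Conditions: pyridinium chlorochromate (C5H5NH)[CrO3Cl] (3 equiv), NaOAc, 4 Å molecular sieves, CH2Cl2, rt
Reagents that add atoms: pyridinium chlorochromate, c1cc[nH+]cc1.[O-][Cr](=O)(=O)Cl
Why: Babler–Dauben oxidative transposition: the chromate ester of the tertiary allylic alcohol should undergo [3,3]-sigmatropic shift to C7 and be oxidised there, which moves the oxygen from C9 to C7 and the alkene into the tetrasubstituted C8=C9 position; the tertiary silyl ether, acetonide and vinyl group are inert to the buffered oxidant.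

Step 17
Reactants: 25 (13R)-2α,3α-isopropylidenedioxy-13-(triethylsilyloxy)-20-(triisopropylsilyloxy)labda-8,14-dien-7-one
Product: 26 (13R)-2α,3α,13-trihydroxy-20-(triisopropylsilyloxy)labda-8,14-dien-7-one
Conditions: AcOH/H2O/THF (3:1:1), 45 °C
Reagents that add atoms: none
Why: Mild aqueous acid should hydrolyse the acetonide and the tertiary triethylsilyl ether but not the hindered primary triisopropylsilyl ether, exposing the 2α,3α-diol.

Step 18
Reactants: 26 (13R)-2α,3α,13-trihydroxy-20-(triisopropylsilyloxy)labda-8,14-dien-7-one; 27 angelic acid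
Product: 29 (13R)-2α-angeloyloxy-3α,13-dihydroxy-20-(triisopropylsilyloxy)labda-8,14-dien-7-one, via mixed anhydride 28 (not isolated)
Conditions: 27, 2,4,6-trichlorobenzoyl chloride, Et3N, toluene, rt; then 26, 75 °C
Reagents that add atoms: none
Why: Yamaguchi-type esterification through the mixed anhydride, which is attacked at the unshielded angeloyl carbonyl and should transfer the acyl group without Z to E isomerisation; the equatorial 2α-OH should react in preference to the axial 3α-OH next to the gem-dimethyl carbon and to the tertiary C13–OH.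

Step 19
Reactants: 29 (13R)-2α-angeloyloxy-3α,13-dihydroxy-20-(triisopropylsilyloxy)labda-8,14-dien-7-one
Product: 30 (13R)-2α-angeloyloxy-3α,13,20-trihydroxylabda-8,14-dien-7-one
Conditions: HF·pyridine, pyridine, THF, 0 °C to rt
Reagents that add atoms: none
Why: Fluoride should cleave the primary silyl ether under weakly acidic conditions, which avoid the base-induced acyl migration from O2 to O3.

Step 20
Reactants: 30 (13R)-2α-angeloyloxy-3α,13,20-trihydroxylabda-8,14-dien-7-one
Product: 31 (13R)-3α,20-diacetoxy-2α-angeloyloxy-13-hydroxylabda-8,14-dien-7-one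
Conditions: Ac2O, pyridine, rt (no DMAP)
Reagents that add atoms: acetic anhydride, CC(=O)OC(C)=O
Why: Acetylation of the primary C20–OH and, more slowly, of the axial 3α-OH should proceed in pyridine alone, and leaving out the acyl-transfer catalyst keeps the tertiary allylic C13–OH free.

Step 21
Reactants: 31 (13R)-3α,20-diacetoxy-2α-angeloyloxy-13-hydroxylabda-8,14-dien-7-one
Product: 32 (13R)-3α,20-diacetoxy-2α-angeloyloxylabda-8,14-diene-7α,13-diol (target CNP0180940.1)
Conditions: (S)-2-methyl-CBS-oxazaborolidine (1 equiv), catecholborane, toluene, −78 °C; MeOH, then aq. NaH2PO4/Na2HPO4 buffer (pH 7)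
Reagents that add atoms: none
Why: Corey–Bakshi–Shibata reduction: the ketone binds the oxazaborolidine boron anti to the larger α-substituted alkenyl arm (C8) and hydride from catecholborane should be delivered to the β face of C7, setting the 7α (7R) carbinol by reagent control; at this temperature catecholborane neither hydroborates the vinyl group nor reduces the esters.

**Compound list**

1 | methyl 2-oxocyclopentane-1-carboxylate | COC(=O)C1CCCC1=O | starting material
2 | methyl 2-oxo-1-(phenylselanyl)cyclopentane-1-carboxylate | COC(=O)C1([Se]c2ccccc2)CCCC1=O | intermediate (not isolated)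
3 | selenoxide of 2 | COC(=O)C1([Se](=O)c2ccccc2)CCCC1=O | intermediate (not isolated)
4 | methyl 5-oxocyclopent-1-ene-1-carboxylate | COC(=O)C1=CCCC1=O | intermediate
5 | trimethyl(3-methylbut-2-en-1-yl)silane | CC(C)=CC[Si](C)(C)C | starting material
6 | methyl (5R)-5-(2-methylbut-3-en-2-yl)-2-oxocyclopentane-1-carboxylate (C1 epimers and enol in equilibrium) | O=C1CC[C@@H](C(C)(C)C=C)C1C(=O)OC | intermediate
7 | methyl (1R,5S)-5-(2-methylbut-3-en-2-yl)-2-oxo-1-(prop-2-en-1-yl)cyclopentane-1-carboxylate (allyl trans to the tert-alkyl group) | O=C1CC[C@@H](C(C)(C)C=C)[C@@]1(CC=C)C(=O)OC | intermediate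
8 | methyl (3aS,7aR)-4,4-dimethyl-1-oxo-2,3,3a,4,7,7a-hexahydro-1H-indene-7a-carboxylate (trans-fused; C9 ketone, C2=C3 alkene, CO2Me = C20) | O=C1CC[C@H]2C(C)(C)C=CC[C@]12C(=O)OC | intermediate
9 | 2α,3α-diol of 8 (both OH cis to H-5, trans to CO2Me) | O=C1CC[C@H]2C(C)(C)[C@H](O)[C@H](O)C[C@]12C(=O)OC | intermediate
10 | 2α,3α-O-isopropylidene derivative of 9 | O=C1CC[C@H]2C(C)(C)[C@H](OC3(C)C)[C@H](O3)C[C@]12C(=O)OC | intermediate
11 | C9 triisopropylsilyl enol ether of 10 (C9=C7) | CC(C)[Si](C(C)C)(C(C)C)OC1=CC[C@H]2C(C)(C)[C@H](OC3(C)C)[C@H](O3)C[C@]12C(=O)OC | intermediate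
12 | C20 primary alcohol from 11 | CC(C)[Si](C(C)C)(C(C)C)OC1=CC[C@H]2C(C)(C)[C@H](OC3(C)C)[C@H](O3)C[C@]12CO | intermediate
13 | C20 triisopropylsilyl ether of 12 | CC(C)[Si](C(C)C)(C(C)C)OC1=CC[C@H]2C(C)(C)[C@H](OC3(C)C)[C@H](O3)C[C@]12CO[Si](C(C)C)(C(C)C)C(C)C | intermediate
14 | dibromocarbene adduct of 13 (1-siloxy-6,6-dibromobicyclo[3.1.0]hexane unit, cyclopropane on the α face) | CC(C)[Si](C(C)C)(C(C)C)O[C@@]14[C@H](C4(Br)Br)C[C@H]2C(C)(C)[C@H](OC3(C)C)[C@H](O3)C[C@]12CO[Si](C(C)C)(C(C)C)C(C)C | intermediate (not isolated)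
15 | trans-decalin 8-bromo-Δ7-en-9-one (4,4-dimethyl; 2α,3α-acetonide; 10β-CH2OTIPS; 5α-H; C11–C17 absent) | O=C1C(Br)=CC[C@H]2C(C)(C)[C@H](OC3(C)C)[C@H](O3)C[C@]12CO[Si](C(C)C)(C(C)C)C(C)C | intermediate
16 | 8-methyl analogue of 15 (8-methyl-Δ7-en-9-one) | O=C1C(C)=CC[C@H]2C(C)(C)[C@H](OC3(C)C)[C@H](O3)C[C@]12CO[Si](C(C)C)(C(C)C)C(C)C | intermediate
17 | (R)-(−)-linalool | C=C[C@](C)(O)CCC=C(C)C | starting material
18 | (R)-linalool triethylsilyl ether | C=C[C@](C)(O[Si](CC)(CC)CC)CCC=C(C)C | intermediate
19 | (4R)-4-methyl-4-(triethylsilyloxy)hex-5-enal | C=C[C@](C)(O[Si](CC)(CC)CC)CCC=O | intermediate (not isolated)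
20 | (4R)-4-methyl-4-(triethylsilyloxy)hex-5-enoic acid | C=C[C@](C)(O[Si](CC)(CC)CC)CCC(=O)O | intermediate
21 | 2-thioxopyridin-1(2H)-yl (4R)-4-methyl-4-(triethylsilyloxy)hex-5-enoate | C=C[C@](C)(O[Si](CC)(CC)CC)CCC(=O)ON1C=CC=CC1=S | intermediate (not isolated)
22 | (3R)-5-iodo-3-methyl-3-(triethylsilyloxy)pent-1-ene | C=C[C@](C)(O[Si](CC)(CC)CC)CCI | intermediate
23 | (3R)-3-methyl-3-(triethylsilyloxy)pent-4-enyllithium | C=C[C@](C)(O[Si](CC)(CC)CC)CC[Li] | intermediate (not isolated)
24 | (13R)-2α,3α-isopropylidenedioxy-13-(triethylsilyloxy)-20-(triisopropylsilyloxy)labda-7,14-dien-9-ol (9β-OH expected) | C=C[C@](C)(O[Si](CC)(CC)CC)CC[C@]1(O)C(C)=CC[C@H]2C(C)(C)[C@H](OC3(C)C)[C@H](O3)C[C@]12CO[Si](C(C)C)(C(C)C)C(C)C | intermediate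
25 | (13R)-2α,3α-isopropylidenedioxy-13-(triethylsilyloxy)-20-(triisopropylsilyloxy)labda-8,14-dien-7-one | C=C[C@](C)(O[Si](CC)(CC)CC)CCC1=C(C)C(=O)C[C@H]2C(C)(C)[C@H](OC3(C)C)[C@H](O3)C[C@]12CO[Si](C(C)C)(C(C)C)C(C)C | intermediate
26 | (13R)-2α,3α,13-trihydroxy-20-(triisopropylsilyloxy)labda-8,14-dien-7-one | C=C[C@](C)(O)CCC1=C(C)C(=O)C[C@H]2C(C)(C)[C@H](O)[C@H](O)C[C@]12CO[Si](C(C)C)(C(C)C)C(C)C | intermediate
27 | angelic acid, (Z)-2-methylbut-2-enoic acid | C/C=C(/C)C(=O)O | starting material
28 | angelic 2,4,6-trichlorobenzoic anhydride | C/C=C(/C)C(=O)OC(=O)c1c(Cl)cc(Cl)cc1Cl | intermediate (not isolated)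
29 | (13R)-2α-angeloyloxy-3α,13-dihydroxy-20-(triisopropylsilyloxy)labda-8,14-dien-7-one | C=C[C@](C)(O)CCC1=C(C)C(=O)C[C@H]2C(C)(C)[C@H](O)[C@H](OC(=O)/C(C)=C\C)C[C@]12CO[Si](C(C)C)(C(C)C)C(C)C | intermediate
30 | (13R)-2α-angeloyloxy-3α,13,20-trihydroxylabda-8,14-dien-7-one | C=C[C@](C)(O)CCC1=C(C)C(=O)C[C@H]2C(C)(C)[C@H](O)[C@H](OC(=O)/C(C)=C\C)C[C@]12CO | intermediate
31 | (13R)-3α,20-diacetoxy-2α-angeloyloxy-13-hydroxylabda-8,14-dien-7-one | C=C[C@](C)(O)CCC1=C(C)C(=O)C[C@H]2C(C)(C)[C@H](OC(C)=O)[C@H](OC(=O)/C(C)=C\C)C[C@]12COC(C)=O | intermediate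
32 | (13R)-3α,20-diacetoxy-2α-angeloyloxylabda-8,14-diene-7α,13-diol | C=C[C@](C)(O)CCC1=C(C)[C@H](O)C[C@H]2C(C)(C)[C@H](OC(C)=O)[C@H](OC(=O)/C(C)=C\C)C[C@]12COC(C)=O | target

**Summary**

Total step count: 21. Longest linear sequence: 18 steps (steps 1–11 and 15–21); the side-chain branch is steps 12–14.

**Steps most likely to fail**

Step 2. The catalyst may turn over slowly or lose enantiocontrol with the γ,γ-disubstituted allylsilane, whose attack creates a quaternary carbon next to the new stereocentre. Fallback: from 4, a TiCl4-promoted Hosomi–Sakurai addition of 5 (CH2Cl2, −78 °C) would give the racemic keto ester F1. Thermal transesterification with (1R,2S,5R)-menthol (toluene, reflux, DMAP cat.) would give diastereomeric menthyl esters, from which the (5R)-menthyl ester F2 would be separated by crystallisation or chromatography. Methanolysis (MeOH, DMAP cat., reflux) returns to the route at 6.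

Step 10. Cyclopropanation of the congested enol ether may be slow, so that attack of excess alkoxide on the bromo enone competes. Fallback: from 13, Furukawa–Simmons–Smith cyclopropanation (Et2Zn, CH2I2, CH2Cl2, 0 °C) would give the siloxycyclopropane F3. FeCl3 in DMF with pyridine (Ito–Saegusa oxidative ring expansion, cleaving the fused C9–C7 bond through the alkoxy radical) would give the ring-expanded β-chloro ketone F4, and NaOAc in MeOH would eliminate HCl to give the Δ7-en-9-one F5. α-Iodination (I2, pyridine, CH2Cl2) would give the 8-iodo enone F6, and the Suzuki–Miyaura methylation of step 11 returns to the route at 16.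

Step 15. Silyl migration within the lithiated side chain and enolisation in place of addition at the hindered ketone may consume a reagent that is too valuable to use in large excess. Fallback: from 16, but-3-enylmagnesium bromide (large excess) with CeCl3 in THF at −78 °C would give the tertiary alcohol F7. Oxidative transposition with pyridinium chlorochromate as in step 16 would give the 9-(but-3-enyl) enone F8, and Tsuji–Wacker oxidation (PdCl2, CuCl, O2, DMF/H2O) would give the methyl ketone F9. Titanium-promoted asymmetric addition of divinylzinc (Ti(OiPr)4, chiral trans-cyclohexane-1,2-diyl bis(hydroxycamphorsulfonamide) ligand) to the unhindered methyl ketone would give the (13R)-carbinol F10 after chromatographic removal of the C13 epimer. The aqueous acetic acid of step 17 then removes the acetonide and returns to the route at 26.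

**Further compounds**

F1 | step 2 | racemic methyl 5-(2-methylbut-3-en-2-yl)-2-oxocyclopentane-1-carboxylate | O=C1CCC(C(C)(C)C=C)C1C(=O)OC
F2 | step 2 | (1R,2S,5R)-menthyl (5R)-5-(2-methylbut-3-en-2-yl)-2-oxocyclopentane-1-carboxylate | C[C@@H]1CC[C@H]([C@@H](C1)OC(=O)C2C(=O)CC[C@H]2C(C)(C)C=C)C(C)C
F3 | step 10 | methylene adduct of 13 (1-siloxybicyclo[3.1.0]hexane unit, cyclopropane on the α face) | CC(C)[Si](C(C)C)(C(C)C)O[C@@]14[C@H](C4)C[C@H]2C(C)(C)[C@H](OC3(C)C)[C@H](O3)C[C@]12CO[Si](C(C)C)(C(C)C)C(C)C
F4 | step 10 | trans-decalin 7-chloro-9-ketone (2α,3α-acetonide; 10β-CH2OTIPS; C7 epimers) | O=C1CC(Cl)C[C@H]2C(C)(C)[C@H](OC3(C)C)[C@H](O3)C[C@]12CO[Si](C(C)C)(C(C)C)C(C)C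
F5 | step 10 | trans-decalin Δ7-en-9-one without C17 | O=C1C=CC[C@H]2C(C)(C)[C@H](OC3(C)C)[C@H](O3)C[C@]12CO[Si](C(C)C)(C(C)C)C(C)C
F6 | step 10 | trans-decalin 8-iodo-Δ7-en-9-one | O=C1C(I)=CC[C@H]2C(C)(C)[C@H](OC3(C)C)[C@H](O3)C[C@]12CO[Si](C(C)C)(C(C)C)C(C)C
F7 | step 15 | 9-(but-3-enyl)-8-methyl-Δ7-en-9-ol (9β-OH expected; 2α,3α-acetonide; 10β-CH2OTIPS) | C=CCC[C@]1(O)C(C)=CC[C@H]2C(C)(C)[C@H](OC3(C)C)[C@H](O3)C[C@]12CO[Si](C(C)C)(C(C)C)C(C)C
F8 | step 15 | 9-(but-3-enyl)-8-methyl-Δ8-en-7-one | C=CCCC1=C(C)C(=O)C[C@H]2C(C)(C)[C@H](OC3(C)C)[C@H](O3)C[C@]12CO[Si](C(C)C)(C(C)C)C(C)C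
F9 | step 15 | 9-(3-oxobutyl)-8-methyl-Δ8-en-7-one | CC(=O)CCC1=C(C)C(=O)C[C@H]2C(C)(C)[C@H](OC3(C)C)[C@H](O3)C[C@]12CO[Si](C(C)C)(C(C)C)C(C)C
F10 | step 15 | (13R)-13-hydroxy-2α,3α-isopropylidenedioxy-20-(triisopropylsilyloxy)labda-8,14-dien-7-one | C=C[C@](C)(O)CCC1=C(C)C(=O)C[C@H]2C(C)(C)[C@H](OC3(C)C)[C@H](O3)C[C@]12CO[Si](C(C)C)(C(C)C)C(C)C
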